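How much X stands in flasks eta, beta and epsilon at the end, given two earlier runs at other charges of J?

| flask | L | J | remark | time |
|---|---|---|---|---|
| Thursday's | 0.10 M | 1.1 equiv | run made earlier |  |
| Friday's | 0.10 M | 3.3 equiv | run made earlier |  |
| eta | 0.10 M | 0.800 equiv |  | 4.0 h |
| beta | 0.10 M | 1.50 equiv |  | 4.0 h |
| epsilon | 0.10 M | 2.50 equiv |  | 4.0 h |

- Thursday's (time / min: X / %, L / %): 10.0: 2.6, 31.2; 30.0: 4.2, 30.2; 60.0: 4.5, 28.8; 80.0: 3.7, 29.9; 120: 5.7, 28.0
- Friday's (time / min: X / %, L / %): 10.0: 8.7, 21.9; 30.0: 16.5, 20.4; 60.0: 22.8, 19.4; 80.0: 22.0, 20.7; 120: 22.8, 19.5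

(each reading ± 1 percentage point)



- how much X is there at the end, in percent of the L charged: for each flask in turn (eta, beta, epsilon)

Start with Friday's curve. Its first reading, 8.7% after 10.0 min, gives a rough starting slope, and its last three readings average 22.5%, which I read as its level. Drawn on, that slope meets the level at a knee near 25.9 min. Thursday's curve has 2.6% at its first reading and a level, read the same way, of 4.63%, with its knee near 17.8 min. Both knees come earlier than the asked 4.0 h, so I read each new flask as a level.

You now have the two ends of a curve of level against charge, so join them. Call s the X gained per added equivalent of J: here s is 8.14% of the L charged per equivalent. Starting from Thursday's level, my own reckoning gives 2.19% for eta, 7.89% for beta and 16.0% for epsilon. Eta's charge lies below Thursday's, so its number stands outside the two ends.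

The forecast, reckoned another way, gives 1.5%, 9% and 17%, and it calls its own interpolation for the first exchange “the weak point, especially at low J”. It stands lower than my line for eta and higher for beta and epsilon.

The flasks give 2.34%, 7.02% and 15.8%, and the forecast is right within its margin.

    L + J → D + E (k = 0.585 M⁻¹ min⁻¹)
    E + J → D + X (k = 0.545 M⁻¹ min⁻¹)
    X + J ⇌ D + Z (K = 0.850, k = 0.906 M⁻¹ min⁻¹)
    L ⇌ Q (K = 1.80, k = 1.09 min⁻¹)
    J → G (k = 0.101 min⁻¹)

In eta at 0.0928 h, J goes by the path to G 5.3 times as fast as by the path from L + J to D + E, and J, the limiting reagent, stands at 0% of its charge at the asked time. Carried from beta's simulated X by s over the added equivalents, epsilon comes to 15.2%, and epsilon holds 15.8%.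

The earlier runs and the new flask were generated by integration on assumed constants; scatter was added.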